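## The problem

The target is a dihydrochalcone: two benzene rings joined through an ArC(=O)CH2CH2Ar chain, with no stereocentre, so the synthesis turns on regiochemistry and functional-group tolerance. Ring A is an acylphloroglucinol (OH at C2', C4' and C6') with one prenyl group at C3'. C3' and C5' are equivalent until the first prenyl group is in place, so the task there is mono- against di-alkylation and C- against O-alkylation. Ring B is a catechol (OH at C3 and C4) with a prenyl group at C5, ortho to the C4 oxygen only, and this position has to be distinguished from C2 and C6. Both prenyl groups are trisubstituted alkenes next to free phenols. Strong Brønsted or Lewis acids close them to 2,2-dimethylchromans, hydrogenolysis saturates them, and the electron-rich rings are easily oxidised, which rules out Friedel–Crafts acylation of prenylated phenols, benzyl ethers and late oxidations. The feature that opens the molecule is the alternation in ring A: C1' carries the ketone carbon and C2', C4' and C6' carry oxygen, the pattern of a folded tetraketide. Ring A can therefore be made from an open 3,5,7-trioxo ester by forming the single bond C1'–C6'.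

## Retrosynthesis

**Unmasking.** The last disconnection removes the two methoxymethyl (MOM) ethers of ring B, taking target 19 back to 18. MOM ethers are chosen because they must survive NaH, Mg in methanol, a Grignard reagent, a lithium amide and methoxide, and they are the only protecting groups in the route. The forward step needs acid mild enough to leave two ortho-prenyl phenols intact.

**Ring A prenyl group.** The C3'–CH2 bond of 18 is cut to acylphloroglucinol 16 and prenyl bromide 17. With the catechol masked, the only acidic phenols are on ring A, and C3' and C5' are equivalent, so regiochemistry is not an issue. Carrying the prenyl group on C4 of the open chain through the ring closure was considered. It would remove the mono/di problem, but it needs a trianion of a 4-alkylated diketo ester and a more hindered closure, both less secure than the late alkylation. The forward reaction must stop at mono-C-alkylation.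

**Ring A (key disconnection).** The C1'–C6' bond of 16 is cut. Through the non-aromatic triketone 15 this leads back to the open-chain triketo ester 14, whose C1 to C6 become the ring and whose C7 is the ketone. The neighbouring cut, the aryl–carbonyl bond by Friedel–Crafts or Hoesch acylation of phloroglucinol, needs Lewis or strong protic acid that ring B's MOM ethers and prenyl group would not survive. The Claisen closure runs in methoxide, to which both are inert, and 14 contains no ring A at all. The forward reaction must close by Claisen condensation (C6 onto C1) and not by aldol condensation (C2 onto C7).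

**Tetraketide chain.** The C6–C7 bond of 14 is cut to Weinreb amide 10 and trianion 13 of methyl 3,5-dioxohexanoate 12. The amide is preferred to an ester because its chelated tetrahedral adduct holds until the quench, so the more acidic product never meets 13. Ester 12 comes in one step from the commercial pyrone 11 by methanolysis.

**Ring B side chain.** Amide 10 is traced through saturated ester 9 and cinnamate 8 to aldehyde 7. The Cα=Cβ bond of 8 is formed by a Horner–Wadsworth–Emmons reaction. The reduction must take the conjugated alkene and leave the prenyl alkene.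

**Ring B prenyl group.** Aldehyde 7 is the bis-MOM ether of catechol 6, whose C5–CH2 bond is cut by an aromatic Claisen rearrangement. This leads through dienone 5 to the 1,1-dimethylallyl ether 4, then to propargyl ether 3 and to 3,4-dihydroxybenzaldehyde 1 and 3-chloro-3-methylbut-1-yne 2. An ether on O4 has only C5 as a free ortho carbon, so the rearrangement fixes the position. The forward sequence needs etherification at O4, the more acidic hydroxyl (para to the formyl group), and not at O3.

## Roads not taken

**Alternative 1: double aromatic Claisen rearrangement.** Both aryl–CH2(prenyl) bonds are cut at once. Heating the 4',4-bis(1,1-dimethylallyl) ether A1 would move both allyl groups with inversion to C3' and C5, giving the tris-MOM ether A2.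
- Merits: each ring receives exactly one prenyl group at a position fixed by the ortho rule. This is better than step 11 of the chosen plan, where mono-alkylation is controlled only by stoichiometry.
- Weak points: A1 needs the 4'- and 4-hydroxyls free while the 2'-, 6'- and 3-hydroxyls are masked. On ring A this is the reverse of the natural order of reactivity (the 4'-OH reacts first and a chelated ortho-OH last), so protecting-group steps accumulate. The dihydrochalcone skeleton must still be built by some other means. Two tertiary ethers have to be made and semi-hydrogenated, and the ring A ether sits on a very electron-rich ring that can ionize and lose the allyl group.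
- Comparison: the chosen plan gets the skeleton and the oxygen pattern of ring A from one cyclization with only two protecting groups, and it uses the same ether Claisen logic on ring B, where it is simple. Its fallback for step 11 uses this idea on ring A alone.

**Alternative 2: three-component carbonylative coupling.** The two bonds at the ketone carbon are cut. The ring A iodide A3, carbon monoxide and the ring B alkylborane A4 (from aldehyde 7 by methylenation and hydroboration with 9-BBN) would couple under PdCl2(dppf) and K3PO4 to the pentakis-MOM ether A5.
- Merits: the route is convergent, the ring A prenyl group can be placed by directed lithiation with no mono/di problem, and it is about two steps shorter than the chosen plan.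
- Weak points: A3 is an electron-rich iodide with two ortho substituents, so CO insertion has to beat direct alkyl–aryl coupling at a crowded palladium centre. The hydroboration must select the vinyl group over two prenyl alkenes. Five MOM ethers instead of two must come off at the end beside two prenyl phenols.
- Comparison: the chosen plan is longer, but its ring-forming step uses magnesium methoxide in methanol, has direct precedent on the same substrate class, and leaves only two acetals for the final acid step.

**Alternative 3: diene plus alkoxy ynone benzannulation.** The C5'–C6' and C1'–C2' bonds are cut. The 2-prenyl bis(silyloxy)diene A6 and the tert-butoxy ynone A7 (from amide 10) would combine and aromatize by loss of the silyl methyl ether to A8.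
- Merits: ring A is formed with the prenyl group already fixed between two oxygens, so no late C-prenylation is needed. In this respect it is better than the chosen plan.
- Weak points: A7 is a push–pull alkyne of low electrophilicity, and tert-butyl ynol ethers fragment to ketenes on warming. The diene is tetrasubstituted at the prenyl-bearing carbon. Cleaving the tert-butyl aryl ether of A8 needs stronger acid than MOM removal, next to two prenyl phenols. The annulation has no close precedent with alkoxy ynones, and the step count is no lower.
- Comparison: the chosen plan accepts a less selective prenylation in exchange for a ring closure of known type with simple reagents.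

Key step: step 10

## Route

Remark on the chemistry: compounds 12 and 14 exist as keto–enol mixtures and are named and drawn in the all-keto form. The target has no stereocentre, and the only stereochemical element of the route is the E alkene of 8, which is removed in step 6.

Step 1
Reactants: 1 3,4-dihydroxybenzaldehyde; 2 3-chloro-3-methylbut-1-yne
Product: 3 3-hydroxy-4-[(2-methylbut-3-yn-2-yl)oxy]benzaldehyde
Conditions: DBU (1.05 equiv), CuCl2·2H2O (1 mol%), MeCN, 0 °C → rt, N2
Reagents that add atoms: none
Why: Copper-catalysed propargylic etherification of a phenol with a tertiary propargylic chloride; one equivalent of base forms only the phenoxide of the more acidic 4-OH (para to the formyl group), the known site of mono-alkylation of this catechol aldehyde.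

Step 2
Reactants: 3 3-hydroxy-4-[(2-methylbut-3-yn-2-yl)oxy]benzaldehyde
Product: 4 3-hydroxy-4-[(2-methylbut-3-en-2-yl)oxy]benzaldehyde
Conditions: H2 (1 atm), Pd/CaCO3 poisoned with Pb(OAc)2, quinoline, EtOAc, rt
Reagents that add atoms: none
Why: Lindlar semi-hydrogenation of the terminal alkyne stops at the alkene and leaves the aldehyde alone; it must precede heating, because the propargyl ether would otherwise cyclize to a 2,2-dimethylchromene.

Step 3
Reactants: 4 3-hydroxy-4-[(2-methylbut-3-en-2-yl)oxy]benzaldehyde
Product: 6 3,4-dihydroxy-5-(3-methylbut-2-enyl)benzaldehyde, via ortho-dienone 5 (not isolated)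
Conditions: PhNEt2, 140 °C, Ar
Reagents that add atoms: none
Why: Aromatic Claisen rearrangement ([3,3]-sigmatropic shift): the 1,1-dimethylallyl group moves with allylic inversion from O4 to C5, the only ortho carbon bearing hydrogen (C3 carries OH and the para carbon carries the formyl group), and dienone 5 enolizes to the catechol.

Step 4
Reactants: 6 3,4-dihydroxy-5-(3-methylbut-2-enyl)benzaldehyde
Product: 7 3,4-bis(methoxymethoxy)-5-(3-methylbut-2-enyl)benzaldehyde
Conditions: MOMCl (3 equiv), iPr2NEt, CH2Cl2, 0 °C → rt
Reagents that add atoms: chloromethyl methyl ether (MOMCl), COCCl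
Why: Standard O-alkylation of phenols to methoxymethyl ethers under amine base; the small electrophile also reaches the 4-OH flanked by the prenyl group.

Step 5
Reactants: 7 3,4-bis(methoxymethoxy)-5-(3-methylbut-2-enyl)benzaldehyde
Product: 8 methyl (E)-3-[3,4-bis(methoxymethoxy)-5-(3-methylbut-2-enyl)phenyl]prop-2-enoate
Conditions: (MeO)2P(O)CH2CO2Me, NaH, THF, 0 °C → rt
Reagents that add atoms: trimethyl phosphonoacetate, COC(=O)CP(=O)(OC)OC
Why: Horner–Wadsworth–Emmons olefination of an aromatic aldehyde with a stabilized phosphonate gives the E cinnamate; the geometry is not critical because the alkene is reduced next.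

Step 6
Reactants: 8 methyl (E)-3-[3,4-bis(methoxymethoxy)-5-(3-methylbut-2-enyl)phenyl]prop-2-enoate
Product: 9 methyl 3-[3,4-bis(methoxymethoxy)-5-(3-methylbut-2-enyl)phenyl]propanoate
Conditions: Mg turnings, MeOH, 0 °C → rt; aq. NH4Cl
Reagents that add atoms: none
Why: Dissolving-metal conjugate reduction of a cinnamate by electron transfer from magnesium in methanol; the isolated trisubstituted prenyl alkene and the aryl MOM ethers do not accept electrons under these conditions, and a methyl ester cannot be scrambled by the solvent.

Step 7
Reactants: 9 methyl 3-[3,4-bis(methoxymethoxy)-5-(3-methylbut-2-enyl)phenyl]propanoate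
Product: 10 3-[3,4-bis(methoxymethoxy)-5-(3-methylbut-2-enyl)phenyl]-N-methoxy-N-methylpropanamide
Conditions: MeNH(OMe)·HCl, iPrMgCl, THF, −20 → 0 °C
Reagents that add atoms: N,O-dimethylhydroxylamine hydrochloride, CNOC.Cl
Why: Direct aminolysis of an ester by the magnesium amide of N,O-dimethylhydroxylamine (Weinreb amide formation); the chelated adduct prevents addition of the Grignard reagent to the product.

Step 8
Reactants: 11 4-hydroxy-6-methyl-2H-pyran-2-one
Product: 12 methyl 3,5-dioxohexanoate
Conditions: Mg(OMe)2, MeOH, reflux; cold 1 M HCl
Reagents that add atoms: methanol, CO (delivered as Mg(OMe)2 in MeOH)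
Why: Ring-opening methanolysis of the enol lactone by magnesium methoxide; the product is held as its magnesium chelate, which prevents re-closure and further condensation until the acidic quench.

Step 9
Reactants: 12 methyl 3,5-dioxohexanoate; 10 3-[3,4-bis(methoxymethoxy)-5-(3-methylbut-2-enyl)phenyl]-N-methoxy-N-methylpropanamide
Product: 14 methyl 9-[3,4-bis(methoxymethoxy)-5-(3-methylbut-2-enyl)phenyl]-3,5,7-trioxononanoate, via trilithium trianion 13 (not isolated)
Conditions: LiN(iPr)2 (3.1 equiv per 12), THF, −78 → 0 °C; then 10 (0.67 equiv), −78 → 0 °C; cold dilute HCl to pH 5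
Reagents that add atoms: none
Why: Polyanion acylation: three equivalents of amide base deprotonate C2, C4 and the C6 methyl of 12, and the last-formed terminal carbanion of 13 is the most nucleophilic and adds to the Weinreb amide. The chelated tetrahedral adduct holds until the quench, so the more acidic product is never exposed to 13.

Step 10
Reactants: 14 methyl 9-[3,4-bis(methoxymethoxy)-5-(3-methylbut-2-enyl)phenyl]-3,5,7-trioxononanoate
Product: 16 3-[3,4-bis(methoxymethoxy)-5-(3-methylbut-2-enyl)phenyl]-1-(2,4,6-trihydroxyphenyl)propan-1-one, via cyclic triketone 15 (not isolated)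
Conditions: Mg(OMe)2 (6 equiv), MeOH, rt → 60 °C; cold 1 M HCl to pH 4
Reagents that add atoms: none
Why: Magnesium methoxide turns 14 into a chelated polyenolate in which C6, flanked by the C5 and C7 carbonyls, attacks the C1 ester carbonyl; methoxide leaves and the 2-acylcyclohexane-1,3,5-trione 15 enolizes to the aromatic acylphloroglucinol. The closest known reaction type is the base-mediated Claisen cyclization of 3,5,7-trioxoalkanoate esters and of the corresponding 6-(2-oxoalkyl)-4-hydroxy-2-pyrones to acylphloroglucinols with magnesium methoxide or methanolic hydroxide, the laboratory version of the chalcone-synthase fold. The ring closes in a 6-exo-trig mode (enolate carbon onto an exocyclic ester carbonyl), which forms the C1'–C6' bond and places the acyl carbon on C1' with oxygen on C2', C4' and C6'. No stereocentre is formed. The selectivity needed is Claisen closure over aldol closure of C2 onto C7 (which would give a resorcylate) and over O-acylation to a pyrone. It is secured by the ester terminus (a free acid cannot undergo the Claisen mode), by anhydrous methoxide, and by magnesium chelation of the C5/C7 diketone, which lowers the electrophilicity of C7 and leaves the ester as the acceptor. Aldol addition is reversible while its dehydration is slow in this medium, whereas loss of methoxide and aromatization make the Claisen path irreversible. The singly activated C8 methylene is not deprotonated by methoxide, so closure of C8 onto C3 is not expected, and the ring B prenyl group and MOM ethers are inert to the base.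

Step 11
Reactants: 16 3-[3,4-bis(methoxymethoxy)-5-(3-methylbut-2-enyl)phenyl]-1-(2,4,6-trihydroxyphenyl)propan-1-one; 17 1-bromo-3-methylbut-2-ene (prenyl bromide)
Product: 18 3-[3,4-bis(methoxymethoxy)-5-(3-methylbut-2-enyl)phenyl]-1-[2,4,6-trihydroxy-3-(3-methylbut-2-enyl)phenyl]propan-1-one
Conditions: DBU (1.0 equiv), 17 (1.0 equiv), THF, 0 °C → rt
Reagents that add atoms: none
Why: Base-mediated C-alkylation of an acylphloroglucinol: the monoanion reacts as a vinylogous enolate at a ring carbon between two oxygens in an SN2 displacement on the allylic bromide. C3' and C5' are equivalent, one equivalent of 17 at partial conversion limits 3',5'-dialkylation, and the masked catechol cannot compete.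

Step 12
Reactants: 18 3-[3,4-bis(methoxymethoxy)-5-(3-methylbut-2-enyl)phenyl]-1-[2,4,6-trihydroxy-3-(3-methylbut-2-enyl)phenyl]propan-1-one
Product: 19 3-[3,4-dihydroxy-5-(3-methylbut-2-enyl)phenyl]-1-[2,4,6-trihydroxy-3-(3-methylbut-2-enyl)phenyl]propan-1-one (2',4',6',3,4-pentahydroxy-3',5-diprenyldihydrochalcone)
Conditions: 3 M HCl (aq.), MeOH, rt
Reagents that add atoms: none
Why: Acid-catalysed acetal exchange (MOM ether cleavage) in methanol frees both catechol oxygens; room temperature and short contact are chosen so that the prenyl alkenes ortho to free phenols are not protonated.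

## Compound list

1 | 3,4-dihydroxybenzaldehyde | O=Cc1ccc(O)c(O)c1 | starting material
2 | 3-chloro-3-methylbut-1-yne | CC(C)(Cl)C#C | starting material
3 | 3-hydroxy-4-[(2-methylbut-3-yn-2-yl)oxy]benzaldehyde | O=Cc1ccc(OC(C)(C)C#C)c(O)c1 | intermediate
4 | 3-hydroxy-4-[(2-methylbut-3-en-2-yl)oxy]benzaldehyde | O=Cc1ccc(OC(C)(C)C=C)c(O)c1 | intermediate
5 | 5-hydroxy-3-(3-methylbut-2-enyl)-4-oxocyclohexa-1,5-diene-1-carbaldehyde (racemic, transient) | O=CC1=CC(CC=C(C)C)C(=O)C(O)=C1 | intermediate (not isolated)
6 | 3,4-dihydroxy-5-(3-methylbut-2-enyl)benzaldehyde | O=Cc1cc(O)c(O)c(CC=C(C)C)c1 | intermediate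
7 | 3,4-bis(methoxymethoxy)-5-(3-methylbut-2-enyl)benzaldehyde | O=Cc1cc(CC=C(C)C)c(OCOC)c(OCOC)c1 | intermediate
8 | methyl (E)-3-[3,4-bis(methoxymethoxy)-5-(3-methylbut-2-enyl)phenyl]prop-2-enoate | COC(=O)/C=C/c1cc(CC=C(C)C)c(OCOC)c(OCOC)c1 | intermediate
9 | methyl 3-[3,4-bis(methoxymethoxy)-5-(3-methylbut-2-enyl)phenyl]propanoate | COC(=O)CCc1cc(CC=C(C)C)c(OCOC)c(OCOC)c1 | intermediate
10 | 3-[3,4-bis(methoxymethoxy)-5-(3-methylbut-2-enyl)phenyl]-N-methoxy-N-methylpropanamide | CON(C)C(=O)CCc1cc(CC=C(C)C)c(OCOC)c(OCOC)c1 | intermediate
11 | 4-hydroxy-6-methyl-2H-pyran-2-one | Cc1cc(O)cc(=O)o1 | starting material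
12 | methyl 3,5-dioxohexanoate | COC(=O)CC(=O)CC(C)=O | intermediate
13 | trilithium trianion of methyl 3,5-dioxohexanoate (tris-enolate) | [Li+].[Li+].[Li+].C=C([O-])C=C([O-])C=C([O-])OC | intermediate (not isolated)
14 | methyl 9-[3,4-bis(methoxymethoxy)-5-(3-methylbut-2-enyl)phenyl]-3,5,7-trioxononanoate | COC(=O)CC(=O)CC(=O)CC(=O)CCc1cc(CC=C(C)C)c(OCOC)c(OCOC)c1 | intermediate
15 | 2-{3-[3,4-bis(methoxymethoxy)-5-(3-methylbut-2-enyl)phenyl]propanoyl}cyclohexane-1,3,5-trione | O=C(CCc1cc(CC=C(C)C)c(OCOC)c(OCOC)c1)C1C(=O)CC(=O)CC1=O | intermediate (not isolated)
16 | 3-[3,4-bis(methoxymethoxy)-5-(3-methylbut-2-enyl)phenyl]-1-(2,4,6-trihydroxyphenyl)propan-1-one | O=C(CCc1cc(CC=C(C)C)c(OCOC)c(OCOC)c1)c1c(O)cc(O)cc1O | intermediate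
17 | 1-bromo-3-methylbut-2-ene (prenyl bromide) | CC(C)=CCBr | starting material
18 | 3-[3,4-bis(methoxymethoxy)-5-(3-methylbut-2-enyl)phenyl]-1-[2,4,6-trihydroxy-3-(3-methylbut-2-enyl)phenyl]propan-1-one | CC(C)=CCc1c(O)cc(O)c(C(=O)CCc2cc(CC=C(C)C)c(OCOC)c(OCOC)c2)c1O | intermediate
19 | 3-[3,4-dihydroxy-5-(3-methylbut-2-enyl)phenyl]-1-[2,4,6-trihydroxy-3-(3-methylbut-2-enyl)phenyl]propan-1-one | CC(C)=CCc1cc(CCC(=O)c2c(O)cc(O)c(CC=C(C)C)c2O)cc(O)c1O | target

## Step count and least certain steps

Total: 12 steps. Longest linear sequence: 11 steps (steps 1–7, then 9–12); step 8 is a one-step branch.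

**Step 10 (key step).** The closure may take the aldol course (chain C2 onto the C7 ketone, then dehydration to a resorcylate) or end as a pyrone by O-acylation. The reason is that C7 is an aliphatic ketone here and more electrophilic than the aryl ketones on which the Claisen mode is best documented. The fallback gives up the ring closure and sets out from amide 10. Phloroglucinol would be converted with MOMCl and NaH into 1,3,5-tris(methoxymethoxy)benzene F1. Lithiation between two MOM-oxy groups (n-BuLi, THF, 0 °C) and alkylation through the copper species (CuI, then 17) would give 1,3,5-tris(methoxymethoxy)-2-(3-methylbut-2-enyl)benzene F2. A second directed lithiation at one of the two equivalent positions flanked by MOM-oxy groups, followed by addition to 10, would give the pentakis(methoxymethyl) ether of the target F3 (the same compound as A5). The acid treatment of step 12 would then bring the route back at 19.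

**Step 9.** The basic terminal carbanion of 13 may take a proton from the α-methylene of amide 10 instead of acylating, or the third deprotonation of 12 may be incomplete, and the product may cyclize on work-up. The fallback sets out from pyrone 11 and amide 10. The dianion of 11 (two equivalents of LiN(iPr)2, THF, −78 °C), which is less basic than a trianion, would be acylated at its methyl carbon by 10. This gives 6-{4-[3,4-bis(methoxymethoxy)-5-(3-methylbut-2-enyl)phenyl]-2-oxobutyl}-4-hydroxy-2H-pyran-2-one F4, a stable lactone form of the tetraketide. Mg(OMe)2 in methanol would open F4 to the magnesium enolate of 14 in the flask, where the route is rejoined and the conditions of step 10 carry it on to 16.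

**Step 11.** Over-alkylation to the 3',5'-diprenyl compound, O-alkylation and geminal dialkylation may compete, because the mono-prenyl product is as nucleophilic as 16. The fallback sets out from 16 and repeats the ether Claisen sequence of steps 1–3 on ring A. Etherification of the 4'-OH (the most acidic hydroxyl, not hydrogen-bonded to the ketone) with 2, DBU and catalytic CuCl2·2H2O would give 3-[3,4-bis(methoxymethoxy)-5-(3-methylbut-2-enyl)phenyl]-1-{2,6-dihydroxy-4-[(2-methylbut-3-yn-2-yl)oxy]phenyl}propan-1-one F5. Semi-hydrogenation over Pd/CaCO3 poisoned with Pb(OAc)2 would give the corresponding 4'-(2-methylbut-3-en-2-yl) ether F6. Gentle heating would move the single allyl group to C3' (C3' and C5' are equivalent), and the route is rejoined at 18.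

**Step 12.** The acid may add the freed phenols or methanol to the prenyl double bonds (chroman formation), most easily on the very electron-rich ring A, where the prenyl group sits between two free hydroxyls. The fallback changes the order of events and sets out from 16. The MOM ethers would be removed before ring A is prenylated, so that only the less sensitive ring B prenyl group meets acid, giving 3-[3,4-dihydroxy-5-(3-methylbut-2-enyl)phenyl]-1-(2,4,6-trihydroxyphenyl)propan-1-one F7. One equivalent of DBU would then deprotonate only the much more acidic acylphloroglucinol, and alkylation with 17 would return the route at 19.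

**Step 1.** The etherification may not be confined to O4 (some O3 ether and bis-ether), and the tertiary chloride may be lost by elimination, because the copper-stabilised propargylic cation discriminates less than an SN2 electrophile. The fallback sets out from 1 and uses palladium-catalysed allylic etherification instead. The reagent tert-butyl (2-methylbut-3-en-2-yl) carbonate F8 would be prepared from 2-methylbut-3-en-2-ol and di-tert-butyl dicarbonate. With Pd(PPh3)4 in THF at 0 °C it should transfer the tertiary allyl group to the more acidic 4-OH under base-free conditions, giving 4 directly and bypassing 3. This fallback still relies on the acidity difference between the two hydroxyls.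

## Further compounds

F1 | step 10 | 1,3,5-tris(methoxymethoxy)benzene | COCOc1cc(OCOC)cc(OCOC)c1
F2 | step 10 | 1,3,5-tris(methoxymethoxy)-2-(3-methylbut-2-enyl)benzene | COCOc1cc(OCOC)c(CC=C(C)C)c(OCOC)c1
F3 | step 10 | 3-[3,4-bis(methoxymethoxy)-5-(3-methylbut-2-enyl)phenyl]-1-[2,4,6-tris(methoxymethoxy)-3-(3-methylbut-2-enyl)phenyl]propan-1-one | COCOc1cc(OCOC)c(CC=C(C)C)c(OCOC)c1C(=O)CCc1cc(CC=C(C)C)c(OCOC)c(OCOC)c1
F4 | step 9 | 6-{4-[3,4-bis(methoxymethoxy)-5-(3-methylbut-2-enyl)phenyl]-2-oxobutyl}-4-hydroxy-2H-pyran-2-one | O=C(CCc1cc(CC=C(C)C)c(OCOC)c(OCOC)c1)Cc1cc(O)cc(=O)o1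
F5 | step 11 | 3-[3,4-bis(methoxymethoxy)-5-(3-methylbut-2-enyl)phenyl]-1-{2,6-dihydroxy-4-[(2-methylbut-3-yn-2-yl)oxy]phenyl}propan-1-one | C#CC(C)(C)Oc1cc(O)c(C(=O)CCc2cc(CC=C(C)C)c(OCOC)c(OCOC)c2)c(O)c1
F6 | step 11 | 3-[3,4-bis(methoxymethoxy)-5-(3-methylbut-2-enyl)phenyl]-1-{2,6-dihydroxy-4-[(2-methylbut-3-en-2-yl)oxy]phenyl}propan-1-one | C=CC(C)(C)Oc1cc(O)c(C(=O)CCc2cc(CC=C(C)C)c(OCOC)c(OCOC)c2)c(O)c1
F7 | step 12 | 3-[3,4-dihydroxy-5-(3-methylbut-2-enyl)phenyl]-1-(2,4,6-trihydroxyphenyl)propan-1-one | O=C(CCc1cc(O)c(O)c(CC=C(C)C)c1)c1c(O)cc(O)cc1O
F8 | step 1 | tert-butyl (2-methylbut-3-en-2-yl) carbonate | C=CC(C)(C)OC(=O)OC(C)(C)C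
A1 | alternative 1 | 1-{2,6-bis(methoxymethoxy)-4-[(2-methylbut-3-en-2-yl)oxy]phenyl}-3-{3-(methoxymethoxy)-4-[(2-methylbut-3-en-2-yl)oxy]phenyl}propan-1-one | C=CC(C)(C)Oc1cc(OCOC)c(C(=O)CCc2ccc(OC(C)(C)C=C)c(OCOC)c2)c(OCOC)c1
A2 | alternative 1 | 1-[4-hydroxy-2,6-bis(methoxymethoxy)-3-(3-methylbut-2-enyl)phenyl]-3-[4-hydroxy-3-(methoxymethoxy)-5-(3-methylbut-2-enyl)phenyl]propan-1-one | CC(C)=CCc1c(O)cc(OCOC)c(C(=O)CCc2cc(CC=C(C)C)c(O)c(OCOC)c2)c1OCOC
A3 | alternative 2 | 2-iodo-1,3,5-tris(methoxymethoxy)-4-(3-methylbut-2-enyl)benzene | COCOc1cc(OCOC)c(CC=C(C)C)c(OCOC)c1I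
A4 | alternative 2 | 9-{2-[3,4-bis(methoxymethoxy)-5-(3-methylbut-2-enyl)phenyl]ethyl}-9-borabicyclo[3.3.1]nonane | COCOc1cc(CCB2C3CCCC2CCC3)cc(CC=C(C)C)c1OCOC
A5 | alternative 2 | 3-[3,4-bis(methoxymethoxy)-5-(3-methylbut-2-enyl)phenyl]-1-[2,4,6-tris(methoxymethoxy)-3-(3-methylbut-2-enyl)phenyl]propan-1-one | COCOc1cc(OCOC)c(CC=C(C)C)c(OCOC)c1C(=O)CCc1cc(CC=C(C)C)c(OCOC)c(OCOC)c1
A6 | alternative 3 | 1-methoxy-2-(3-methylbut-2-enyl)-1,3-bis(trimethylsilyloxy)buta-1,3-diene | COC(O[Si](C)(C)C)=C(CC=C(C)C)C(=C)O[Si](C)(C)C
A7 | alternative 3 | 5-[3,4-bis(methoxymethoxy)-5-(3-methylbut-2-enyl)phenyl]-1-tert-butoxypent-1-yn-3-one | CC(C)(C)OC#CC(=O)CCc1cc(CC=C(C)C)c(OCOC)c(OCOC)c1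
A8 | alternative 3 | 3-[3,4-bis(methoxymethoxy)-5-(3-methylbut-2-enyl)phenyl]-1-[6-tert-butoxy-2,4-dihydroxy-3-(3-methylbut-2-enyl)phenyl]propan-1-one | CC(C)(C)Oc1cc(O)c(CC=C(C)C)c(O)c1C(=O)CCc1cc(CC=C(C)C)c(OCOC)c(OCOC)c1
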